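**Retrosynthetic overview** (quinone unit C1–C8a, naphthyl unit C1'–C8a', joined C3–C1')
1. The target is unveiled last from the tris-benzyl ether of its hydroquinone by hydrogenolysis and air oxidation.
2. The cresol ring C5'–C8' is opened at C4a'–C5' to a 4-aryl-3-methylcyclobut-2-enone, which re-forms it by thermal opening to a vinylketene and six-electron closure. This rests on ring C5'–C8' carrying only the C5' hydroxyl and the C7' methyl, and on C4a' being the only unsubstituted ortho carbon of the resorcinol ring because C1' holds the quinone.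
3. The cyclobutenone comes from an arylacetic dimethylamide and propyne by keteniminium [2+2] cycloaddition.
4. The C3–C1' biaryl bond comes from Suzuki coupling of a bromo amide (from 3,5-dimethoxyphenylacetic acid) with a bis-benzyl quinol boronate (from plumbagin).
5. Ring order: quinone bicycle and resorcinol ring are bought; then biaryl bond, four-membered ring, cresol ring, and finally the quinone oxidation level.

Key step: step 13

Remark: the target is drawn without configuration at the hindered C3–C1' axis, so it is taken as the racemate and the axis is not controlled.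

Remark: bromination of a 3-alkoxy-5-hydroxyarene para to the free phenol is not dependable, so the two resorcinol oxygens are told apart as acetate and methyl ether before bromination (steps 2–6).

**Step 1**
Reactants: 1 3,5-dimethoxyphenylacetic acid
Product: 3 2-(3,5-dimethoxyphenyl)-N,N-dimethylacetamide, via acid chloride 2 (not isolated)
Conditions: (COCl)2, DMF (cat.), CH2Cl2, 0 °C to rt; then Me2NH (2 M in THF, excess), 0 °C
Reagents that add atoms: dimethylamine, CNC
Why: Acid chloride formation followed by amidation is a dependable acyl substitution and installs the tertiary amide from which the keteniminium ion of step 12 is made.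

**Step 2**
Reactants: 3 2-(3,5-dimethoxyphenyl)-N,N-dimethylacetamide
Product: 4 2-(3-hydroxy-5-methoxyphenyl)-N,N-dimethylacetamide
Conditions: NaSEt, DMF, 140 °C; aq. HCl work-up
Reagents that add atoms: none
Why: SN2 demethylation of an aryl methyl ether by thiolate should stop after one methyl group, because the phenoxide formed deactivates the ring toward loss of the second, and the tertiary amide is inert to thiolate.

**Step 3**
Reactants: 4 2-(3-hydroxy-5-methoxyphenyl)-N,N-dimethylacetamide
Product: 5 3-[2-(dimethylamino)-2-oxoethyl]-5-methoxyphenyl acetate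
Conditions: Ac2O, pyridine, DMAP (cat.), CH2Cl2, rt
Reagents that add atoms: acetic anhydride, CC(=O)OC(C)=O
Why: O-Acetylation turns the phenol oxygen into a weak donor, so that the methoxy group alone directs the bromination of step 4.

**Step 4**
Reactants: 5 3-[2-(dimethylamino)-2-oxoethyl]-5-methoxyphenyl acetate
Product: 6 2-bromo-3-[2-(dimethylamino)-2-oxoethyl]-5-methoxyphenyl acetate
Conditions: NBS, MeCN, 0 °C to rt, dark
Reagents that add atoms: N-bromosuccinimide, O=C1CCC(=O)N1Br
Why: In this electrophilic aromatic bromination the methoxy group is a far stronger para director than the acetoxy group, so bromine should enter the carbon para to OMe (between the acetoxy and the CH2 group), while the carbon between the two oxygens stays free as it does in 3,5-dioxygenated toluenes.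

**Step 5**
Reactants: 6 2-bromo-3-[2-(dimethylamino)-2-oxoethyl]-5-methoxyphenyl acetate
Product: 7 2-(2-bromo-3-hydroxy-5-methoxyphenyl)-N,N-dimethylacetamide
Conditions: K2CO3 (cat.), MeOH, rt
Reagents that add atoms: none
Why: Base-catalysed transesterification to methanol should remove the aryl acetate under conditions that leave the tertiary amide and the aryl bromide untouched.

**Step 6**
Reactants: 7 2-(2-bromo-3-hydroxy-5-methoxyphenyl)-N,N-dimethylacetamide
Product: 8 2-[3-(benzyloxy)-2-bromo-5-methoxyphenyl]-N,N-dimethylacetamide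
Conditions: BnBr, K2CO3, DMF, rt
Reagents that add atoms: benzyl bromide, BrCc1ccccc1
Why: Williamson etherification of the phenoxide places on the future C2' oxygen a group that survives palladium, triflic anhydride and heat and is removed with the other benzyl ethers in step 14.

**Step 7**
Reactants: 9 plumbagin (5-hydroxy-2-methylnaphthalene-1,4-dione)
Product: 11 3-bromo-5-hydroxy-2-methylnaphthalene-1,4-dione, via trans-dibromide 10 (not isolated)
Conditions: Br2, AcOH, rt; then NaOAc, 80 °C
Reagents that add atoms: bromine, BrBr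
Why: Bromine adds across the only unsubstituted quinone double bond C2=C3, and acetate-induced loss of HBr (the C3 proton is alpha to C4=O) returns the quinone with bromine at C3; the hydrogen-bonded, carbonyl-deactivated phenol ring should not be brominated.

**Step 8**
Reactants: 11 3-bromo-5-hydroxy-2-methylnaphthalene-1,4-dione
Product: 12 3-bromo-5-methoxy-2-methylnaphthalene-1,4-dione
Conditions: MeI, Ag2O, CH2Cl2, rt, dark
Reagents that add atoms: iodomethane, CI
Why: Silver oxide-mediated O-methylation alkylates the chelated peri hydroxyl under neutral conditions, which avoids attack of a basic nucleophile on the bromoquinone.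

**Step 9**
Reactants: 12 3-bromo-5-methoxy-2-methylnaphthalene-1,4-dione
Product: 14 1,4-bis(benzyloxy)-3-bromo-5-methoxy-2-methylnaphthalene, via bromohydroquinone 13 (not isolated)
Conditions: Na2S2O4, EtOAc/H2O, rt; organic layer concentrated under Ar; then BnBr, Cs2CO3, DMF, rt
Reagents that add atoms: benzyl bromide, BrCc1ccccc1
Why: Dithionite reduces the quinone to the hydroquinone without touching the aryl bromide, and double Williamson benzylation under argon locks the quinol as ethers that tolerate organolithium and palladium chemistry.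

**Step 10**
Reactants: 14 1,4-bis(benzyloxy)-3-bromo-5-methoxy-2-methylnaphthalene
Product: 16 2-[1,4-bis(benzyloxy)-8-methoxy-3-methylnaphthalen-2-yl]-4,4,5,5-tetramethyl-1,3,2-dioxaborolane, via aryllithium 15 (not isolated)
Conditions: n-BuLi, THF, −78 °C; then i-PrOBpin, −78 °C to rt
Reagents that add atoms: 2-isopropoxy-4,4,5,5-tetramethyl-1,3,2-dioxaborolane, CC(C)OB1OC(C)(C)C(C)(C)O1
Why: Bromine–lithium exchange at −78 °C is faster than deprotonation of the benzyl ethers, and the aryllithium is trapped by the borate ester to give the pinacol boronate.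

**Step 11**
Reactants: 8 2-[3-(benzyloxy)-2-bromo-5-methoxyphenyl]-N,N-dimethylacetamide; 16 2-[1,4-bis(benzyloxy)-8-methoxy-3-methylnaphthalen-2-yl]-4,4,5,5-tetramethyl-1,3,2-dioxaborolane
Product: 17 2-{3-(benzyloxy)-2-[1,4-bis(benzyloxy)-8-methoxy-3-methylnaphthalen-2-yl]-5-methoxyphenyl}-N,N-dimethylacetamide (racemic about the new axis)
Conditions: Pd(OAc)2, SPhos, K3PO4, PhMe/H2O, 100 °C
Reagents that add atoms: none
Why: Suzuki–Miyaura coupling with a bulky dialkylbiarylphosphine ligand is an established way to biaryls with four ortho substituents, and the amide, ethers and benzylic CH2 are inert to phosphate base.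

**Step 12**
Reactants: 17 biaryl dimethylamide; 18 propyne
Product: 21 4-{3-(benzyloxy)-2-[1,4-bis(benzyloxy)-8-methoxy-3-methylnaphthalen-2-yl]-5-methoxyphenyl}-3-methylcyclobut-2-en-1-one (racemic at C4; both rotamers about the biaryl axis), via keteniminium triflate 19 (not isolated), via cyclobuteniminium triflate 20 (not isolated)
Conditions: Tf2O, 2,4,6-collidine, propyne (excess), CH2Cl2, −78 °C to 40 °C, sealed tube; then sat. aq. NaHCO3, rt
Reagents that add atoms: water, O
Why: In this keteniminium–alkyne [2+2] cycloaddition, O-triflation of the amide and loss of triflic acid give the aldoketeniminium ion, whose central carbon attacks the unsubstituted alkyne carbon (the methyl-bearing vinyl cation is the more stable) before the ring closes at the benzylic carbon, so that hydrolysis of the iminium salt should give the 3-methyl-4-aryl enone; C4 forms as a racemate without control, which does not matter because it becomes sp2 in step 13, and Friedel–Crafts closure onto the quinol ring is blocked because both of its carbons next to the axis are substituted.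

**Step 13**
Reactants: 21 4-aryl-3-methylcyclobut-2-en-1-one
Product: 24 6-(benzyloxy)-5-[1,4-bis(benzyloxy)-8-methoxy-3-methylnaphthalen-2-yl]-8-methoxy-3-methylnaphthalen-1-ol (racemic about the axis), via vinylketene 22 (not isolated), via dienone 23 (not isolated)
Conditions: PhMe (0.01 M), 110 °C, Ar
Reagents that add atoms: none
Why: Heat opens the strained enone by conrotatory four-electron cleavage of C1–C4 to a vinylketene, and only the isomer with the aryl group turned inward, (Z)-22, can bring its ketene carbon to the ring; the outward isomer can only return to 21, so the reversible opening should funnel material through (Z)-22. The ketene C=C, the C(Me)=CH bond and the aryl C8a'=C4a' bond then close in a disrotatory six-electron electrocyclisation that forms C4a'–C5' and the six-membered ring C5'–C8' as dienone 23, which tautomerises to the aromatic 5'-naphthol with the methyl group at C7'. The closest known reaction is the thermal rearrangement of 4-arylcyclobutenones to 1-naphthols, the ring-forming stage of cyclobutenone benzannulations, which also proceeds when the second C4 substituent is hydrogen. No stereocentre is created: C4 of 21 becomes the sp2 carbon C8', so both C4 epimers and both rotamers about the axis converge on racemic 24. The step needs closure at C4a' only, and the substrate secures this because the other ortho carbon (C1') carries the quinol naphthyl group, while high dilution under neutral conditions should keep the ketene from acylating the product phenol and spares the benzyl ethers.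

**Step 14**
Reactants: 24 tris-benzyl naphthol
Product: 26 3-(2,5-dihydroxy-4-methoxy-7-methylnaphthalen-1-yl)-5-methoxy-2-methylnaphthalene-1,4-dione (target; racemic about the axis), via hydroquinone 25 (not isolated)
Conditions: H2 (1 atm), Pd/C, EtOAc/MeOH, rt; filtration; then air, rt
Reagents that add atoms: none
Why: Hydrogenolysis cleaves the three aryl benzyl ethers, and the resulting 1,4-naphthohydroquinone ring should be oxidised by air to the quinone while the naphthol ring, which has no para-dihydroxy pattern, stays at the phenol level.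

**Compound list**
1 | 3,5-dimethoxyphenylacetic acid | COc1cc(CC(O)=O)cc(OC)c1 | starting material
2 | 2-(3,5-dimethoxyphenyl)acetyl chloride (not isolated) | COc1cc(CC(Cl)=O)cc(OC)c1 | intermediate
3 | 2-(3,5-dimethoxyphenyl)-N,N-dimethylacetamide | COc1cc(CC(=O)N(C)C)cc(OC)c1 | intermediate
4 | 2-(3-hydroxy-5-methoxyphenyl)-N,N-dimethylacetamide | COc1cc(O)cc(CC(=O)N(C)C)c1 | intermediate
5 | 3-[2-(dimethylamino)-2-oxoethyl]-5-methoxyphenyl acetate | COc1cc(OC(C)=O)cc(CC(=O)N(C)C)c1 | intermediate
6 | 2-bromo-3-[2-(dimethylamino)-2-oxoethyl]-5-methoxyphenyl acetate | COc1cc(OC(C)=O)c(Br)c(CC(=O)N(C)C)c1 | intermediate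
7 | 2-(2-bromo-3-hydroxy-5-methoxyphenyl)-N,N-dimethylacetamide | COc1cc(O)c(Br)c(CC(=O)N(C)C)c1 | intermediate
8 | 2-[3-(benzyloxy)-2-bromo-5-methoxyphenyl]-N,N-dimethylacetamide | COc1cc(OCc2ccccc2)c(Br)c(CC(=O)N(C)C)c1 | intermediate
9 | plumbagin (5-hydroxy-2-methylnaphthalene-1,4-dione) | CC1=CC(=O)c2c(O)cccc2C1=O | starting material
10 | trans-2,3-dibromo-5-hydroxy-2-methyl-2,3-dihydronaphthalene-1,4-dione (racemic, one enantiomer drawn; not isolated) | C[C@]1(Br)[C@H](Br)C(=O)c2c(O)cccc2C1=O | intermediate
11 | 3-bromo-5-hydroxy-2-methylnaphthalene-1,4-dione | CC1=C(Br)C(=O)c2c(O)cccc2C1=O | intermediate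
12 | 3-bromo-5-methoxy-2-methylnaphthalene-1,4-dione | CC1=C(Br)C(=O)c2c(OC)cccc2C1=O | intermediate
13 | 3-bromo-5-methoxy-2-methylnaphthalene-1,4-diol (not isolated) | Cc1c(O)c2cccc(OC)c2c(O)c1Br | intermediate
14 | 1,4-bis(benzyloxy)-3-bromo-5-methoxy-2-methylnaphthalene | Cc1c(OCc2ccccc2)c2cccc(OC)c2c(OCc2ccccc2)c1Br | intermediate
15 | [1,4-bis(benzyloxy)-8-methoxy-3-methylnaphthalen-2-yl]lithium (not isolated) | Cc1c(OCc2ccccc2)c2cccc(OC)c2c(OCc2ccccc2)c1[Li] | intermediate
16 | 2-[1,4-bis(benzyloxy)-8-methoxy-3-methylnaphthalen-2-yl]-4,4,5,5-tetramethyl-1,3,2-dioxaborolane | Cc1c(OCc2ccccc2)c2cccc(OC)c2c(OCc2ccccc2)c1B1OC(C)(C)C(C)(C)O1 | intermediate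
17 | 2-{3-(benzyloxy)-2-[1,4-bis(benzyloxy)-8-methoxy-3-methylnaphthalen-2-yl]-5-methoxyphenyl}-N,N-dimethylacetamide (racemic about the axis) | CN(C)C(=O)Cc1cc(OC)cc(OCc2ccccc2)c1-c1c(C)c(OCc2ccccc2)c2cccc(OC)c2c1OCc1ccccc1 | intermediate
18 | propyne | CC#C | starting material
19 | N-(2-arylethenylidene)-N-methylmethanaminium triflate, aryl = the biaryl group of 17 (not isolated) | C[N+](C)=C=Cc1cc(OC)cc(OCc2ccccc2)c1-c1c(C)c(OCc2ccccc2)c2cccc(OC)c2c1OCc1ccccc1.[O-]S(=O)(=O)C(F)(F)F | intermediate
20 | N-(4-aryl-3-methylcyclobut-2-en-1-ylidene)-N-methylmethanaminium triflate, aryl = the biaryl group of 17 (racemic; not isolated) | C[N+](C)=C1C=C(C)C1c1cc(OC)cc(OCc2ccccc2)c1-c1c(C)c(OCc2ccccc2)c2cccc(OC)c2c1OCc1ccccc1.[O-]S(=O)(=O)C(F)(F)F | intermediate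
21 | 4-{3-(benzyloxy)-2-[1,4-bis(benzyloxy)-8-methoxy-3-methylnaphthalen-2-yl]-5-methoxyphenyl}-3-methylcyclobut-2-en-1-one (racemic at C4, one enantiomer drawn; both rotamers about the axis) | CC1=CC(=O)[C@H]1c1cc(OC)cc(OCc2ccccc2)c1-c1c(C)c(OCc2ccccc2)c2cccc(OC)c2c1OCc1ccccc1 | intermediate
22 | (3Z)-4-aryl-3-methylbuta-1,3-dien-1-one, aryl = the biaryl group of 17 (not isolated) | O=C=C/C(C)=C\c1cc(OC)cc(OCc2ccccc2)c1-c1c(C)c(OCc2ccccc2)c2cccc(OC)c2c1OCc1ccccc1 | intermediate
23 | 6-(benzyloxy)-5-[1,4-bis(benzyloxy)-8-methoxy-3-methylnaphthalen-2-yl]-8-methoxy-3-methylnaphthalen-1(8aH)-one (configuration at C8a not controlled; not isolated) | CC1=CC(=O)C2C(OC)=CC(OCc3ccccc3)=C(c3c(C)c(OCc4ccccc4)c4cccc(OC)c4c3OCc3ccccc3)C2=C1 | intermediate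
24 | 6-(benzyloxy)-5-[1,4-bis(benzyloxy)-8-methoxy-3-methylnaphthalen-2-yl]-8-methoxy-3-methylnaphthalen-1-ol (racemic about the axis) | Cc1c(OCc2ccccc2)c2cccc(OC)c2c(OCc2ccccc2)c1-c1c(OCc2ccccc2)cc(OC)c2c(O)cc(C)cc12 | intermediate
25 | 3-(2,5-dihydroxy-4-methoxy-7-methylnaphthalen-1-yl)-5-methoxy-2-methylnaphthalene-1,4-diol (not isolated) | Cc1c(O)c2cccc(OC)c2c(O)c1-c1c(O)cc(OC)c2c(O)cc(C)cc12 | intermediate
26 | 3-(2,5-dihydroxy-4-methoxy-7-methylnaphthalen-1-yl)-5-methoxy-2-methylnaphthalene-1,4-dione (racemic about the axis) | COc1cccc2c1C(=O)C(c1c(O)cc(OC)c3c(O)cc(C)cc13)=C(C)C2=O | target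

**Step count**
Total: 14 steps. Longest linear sequence: 10 steps (steps 1–6, then 11–14).

**Steps most likely to fail**

Step 13. The vinylketene formed by outward rotation of the aryl group cannot cyclise, and it may be consumed by dimerisation or by acylating the product phenol faster than it returns to the cyclobutenone. Closure at the carbon next to the methoxy group may also be slow. The fallback sets out from 21 and comes back at 24. It makes the interception productive and closes the ring by acylation instead of electrocyclisation. Heating 21 in PhMe/MeOH at 90 °C lets methanol trap the outward-opened ketene (3E)-4-aryl-3-methylbuta-1,3-dien-1-one F1 as methyl (E)-4-aryl-3-methylbut-3-enoate F2. Saponification (LiOH, THF/H2O) gives (E)-4-aryl-3-methylbut-3-enoic acid F3. NaOAc in Ac2O at 140 °C then forms the mixed anhydride, whose double-bond isomers equilibrate through its dienol acetate, and intramolecular Friedel–Crafts acylation at the activated C4a' should give the naphthyl acetate of 24 F4. Methanolysis (K2CO3, MeOH) returns 24.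

Step 12. The keteniminium ion sits next to the bulky ortho naphthyl group, so capture of volatile propyne may be slow and self-condensation or acid-induced loss of benzyl ethers may take over. The fallback sets out from 8 and comes back at 24. It runs the cycloaddition and the ring closure on the small fragment and makes the biaryl bond last. Amide 8 with Tf2O, collidine and propyne, then aqueous NaHCO3, should give 4-[3-(benzyloxy)-2-bromo-5-methoxyphenyl]-3-methylcyclobut-2-en-1-one F5. Heating in PhMe at 110 °C should give 6-(benzyloxy)-5-bromo-8-methoxy-3-methylnaphthalen-1-ol F6, the bromine blocking the second ortho carbon. Suzuki–Miyaura coupling of F6 with boronate 16 (Pd(OAc)2, SPhos, K3PO4, PhMe/H2O) then gives 24.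

Step 11. Protodeboronation of the electron-rich, doubly ortho-substituted boronate may outrun transmetalation, and reductive elimination to a biaryl with four ortho substituents may be slow. The fallback sets out from 8, uses bromoquinone 12 and comes back at 17. It reverses the roles of the partners and couples at the quinone oxidation level, where C3 is flanked by a flat carbonyl group instead of a benzyloxy group. Miyaura borylation of 8 (B2pin2, Pd(dppf)Cl2, KOAc, dioxane, 90 °C) gives 2-[3-(benzyloxy)-5-methoxy-2-(4,4,5,5-tetramethyl-1,3,2-dioxaborolan-2-yl)phenyl]-N,N-dimethylacetamide F7. Coupling with 12 (Pd(PPh3)4, K3PO4, dioxane, 80 °C) gives the arylquinone 2-[3-(benzyloxy)-5-methoxy-2-(8-methoxy-3-methyl-1,4-dioxo-1,4-dihydronaphthalen-2-yl)phenyl]-N,N-dimethylacetamide F8. Reduction with Na2S2O4 gives the hydroquinone 2-[3-(benzyloxy)-2-(1,4-dihydroxy-8-methoxy-3-methylnaphthalen-2-yl)-5-methoxyphenyl]-N,N-dimethylacetamide F9, which is not isolated and is benzylated (BnBr, Cs2CO3, DMF) to 17.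

**Further compounds**
F1 | step 13 | (3E)-4-aryl-3-methylbuta-1,3-dien-1-one, aryl = the biaryl group of 17 | O=C=C/C(C)=C/c1cc(OC)cc(OCc2ccccc2)c1-c1c(C)c(OCc2ccccc2)c2cccc(OC)c2c1OCc1ccccc1
F2 | step 13 | methyl (E)-4-aryl-3-methylbut-3-enoate, aryl = the biaryl group of 17 | COC(=O)C/C(C)=C/c1cc(OC)cc(OCc2ccccc2)c1-c1c(C)c(OCc2ccccc2)c2cccc(OC)c2c1OCc1ccccc1
F3 | step 13 | (E)-4-aryl-3-methylbut-3-enoic acid, aryl = the biaryl group of 17 | OC(=O)C/C(C)=C/c1cc(OC)cc(OCc2ccccc2)c1-c1c(C)c(OCc2ccccc2)c2cccc(OC)c2c1OCc1ccccc1
F4 | step 13 | 6-(benzyloxy)-5-[1,4-bis(benzyloxy)-8-methoxy-3-methylnaphthalen-2-yl]-8-methoxy-3-methylnaphthalen-1-yl acetate | CC(=O)Oc1cc(C)cc2c(-c3c(C)c(OCc4ccccc4)c4cccc(OC)c4c3OCc3ccccc3)c(OCc3ccccc3)cc(OC)c12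
F5 | step 12 | 4-[3-(benzyloxy)-2-bromo-5-methoxyphenyl]-3-methylcyclobut-2-en-1-one (racemic, one enantiomer drawn) | CC1=CC(=O)[C@H]1c1cc(OC)cc(OCc2ccccc2)c1Br
F6 | step 12 | 6-(benzyloxy)-5-bromo-8-methoxy-3-methylnaphthalen-1-ol | Cc1cc(O)c2c(OC)cc(OCc3ccccc3)c(Br)c2c1
F7 | step 11 | 2-[3-(benzyloxy)-5-methoxy-2-(4,4,5,5-tetramethyl-1,3,2-dioxaborolan-2-yl)phenyl]-N,N-dimethylacetamide | COc1cc(OCc2ccccc2)c(B2OC(C)(C)C(C)(C)O2)c(CC(=O)N(C)C)c1
F8 | step 11 | 2-[3-(benzyloxy)-5-methoxy-2-(8-methoxy-3-methyl-1,4-dioxo-1,4-dihydronaphthalen-2-yl)phenyl]-N,N-dimethylacetamide | COc1cc(OCc2ccccc2)c(C2=C(C)C(=O)c3cccc(OC)c3C2=O)c(CC(=O)N(C)C)c1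
F9 | step 11 | 2-[3-(benzyloxy)-2-(1,4-dihydroxy-8-methoxy-3-methylnaphthalen-2-yl)-5-methoxyphenyl]-N,N-dimethylacetamide | COc1cc(OCc2ccccc2)c(-c2c(C)c(O)c3cccc(OC)c3c2O)c(CC(=O)N(C)C)c1
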